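Amounts come first: at any moment this flask is read as two numbers, target and starting material, both in percent of the starting material charged.

| flask | starting material | partner | temperature | remark | time |
|---|---|---|---|---|---|
| south | 0.58 M | 0.80 equiv | −20 °C | run made earlier |  |
| south-east | 0.58 M | 1.8 equiv | 13 °C | run made earlier |  |
| dawn | 0.58 M | 1.20 equiv | −5 °C |  | 12 min |
| dusk | 0.58 M | 1.20 equiv | −35 °C |  | 12 min |
| spring | 0.58 M | 1.20 equiv | 25 °C |  | 12 min |

- south (time / min: target / %, starting material / %): 2.00: 0, 99.9; 3.00: 0, 100.0; 4.00: 0.8, 100.3; 5.00: 0, 98.9; 8.00: 0.6, 99.5; 12.0: 0.5, 99.1; 20.0: 0.2, 99.6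
- south-east (time / min: target / %, starting material / %): 0.200: 0, 100.1; 0.500: 0, 98.6; 1.00: 1.1, 98.2; 1.50: 1.4, 96.4; 2.50: 4.4, 93.2; 3.00: 4.9, 91.7; 4.00: 7.8, 90.7

(scatter of a reading: 0.5 percentage points)

- amounts and yields of target count crystals too
- given per volume of solution although it is solid: crystals
- the analysis behind the earlier runs scatters by 0.5 percentage points, standard deviation
- reactions considered so far: starting material <-> intermediate + leaving ligand; partner + intermediate -> target; intermediate -> decomposed reagent; intermediate -> side product; crystals <-> target

- the flask that comes out highest in amount of target, in percent of the starting material charged, or "all alike" when all lie within 1.5 percentage points (dawn / dusk / spring / all alike)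
- target at the end, in percent of the starting material charged, dawn
- target at the end, in percent of the starting material charged, dusk
- target at the end, in percent of the starting material charged, spring

What can be frozen from these runs? The capture share (the selectivity of the trapping), meaning target gained per starting material lost. Over the last 3 south-east readings, it comes to 70.1 %.

Why pool the readings? Taken singly, the share reads 59.0 % at 3.00 min and 83.9 % at 4.00 min, and each reading scatters by 0.5 percentage points on a loss of 9.30 % at most.

Where is the weak spot? The share is borrowed from 1.8 equiv of partner at 13 °C, but spring has 1.20 equiv at 25 °C. I carry it unchanged and watch how it holds.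

What does it give for spring? South-east loses starting material at 0.0244 min⁻¹. Kept up for 12 min, that pace costs 25.4 %, and the share turns this into 17.8 % of target. Spring is hotter than south-east, so I take this as a floor, not an estimate.

And the cold flasks? South ends at 0.2 % of target, within the scatter, and dusk is colder still, so I expect nothing readable there. Dawn should stay below the floor, which puts spring ahead.

The forecast also names spring, with 1.6 % for dawn, 0.02 % for dusk and 50 % for spring, which stands above my floor, and for the pace in spring it says “Extrapolating gives k ≈ 0.09 /min at 25 °C”.

The flasks give 2.44 % for dawn, 0.00520 % for dusk and 43.8 % for spring, so spring comes out highest.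

    starting material ⇌ intermediate + leaving ligand (K = 0.0220 M, k = 0.00160 s⁻¹, Ea = 76.0 kJ mol⁻¹, ΔH = 10.0 kJ mol⁻¹)
    partner + intermediate → target (k = 0.0470 L mol⁻¹ s⁻¹, Ea = 46.0 kJ mol⁻¹)
    intermediate → decomposed reagent (k = 0.00290 s⁻¹, Ea = 95.0 kJ mol⁻¹)
    intermediate → side product (k = 0.00270 s⁻¹, Ea = 92.0 kJ mol⁻¹)
    crystals ⇌ target, rate k5*(cs5 - [target]) while solid is left; crystals form when [target] > cs5 (solubility = 0.270 M, k = 0.0520 s⁻¹)
    (constants at 25 °C)

Spring has lost 54.7 % of its starting material by 12.0 min, and the carried share turns that into 38.3 % of target, less than the 43.8 % found. Spring's own share is therefore 80.2 %. The same flask stopped at 5.0 min has lost 32.5 %, which that share turns into 26.0 % of target, and that flask holds 25.2 %.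

The earlier runs and the new flask are calculated for substances that don't exist; the scatter is artificial.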